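4 questions stand on this flask, and one number, counted from the charges, bears on the first and bounds the rest.

starting complex 0.062 M; incoming ligand 0.0589 M; leaving ligand 0.0620 M; protic impurity 1.24 mM; time 15 d

- the state of affairs at 15 d: stopped, and by what, or still going (the incoming ligand has run out first / all of the starting complex has reacted / it is still moving / forward and back rates have come level)
- the complex with four exchanged standing at 15 d, as a percentage of the starting complex charged
- the complex with one exchanged standing at 15 d, as a percentage of the starting complex charged
- the complex with two exchanged standing at 15 d, as a percentage of the starting complex charged

- leaving ligand is meant together with its crystals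
- solid, in amounts per volume of the solution: crystals
- the reaction counts as stopped when no species that holds the starting complex changes by six tenths of a point or more over the second half of the time
- run time (flask): 15 d

    starting complex + incoming ligand → leaving ligand + complex with one exchanged (k1 = 1.03 M⁻¹ h⁻¹)
    complex with one exchanged + incoming ligand → leaving ligand + complex with two exchanged (k2 = 0.672 M⁻¹ h⁻¹)
    complex with two exchanged + incoming ligand → leaving ligand + complex with three exchanged (k3 = 1.61 M⁻¹ h⁻¹)
    complex with three exchanged + incoming ligand → leaving ligand + complex with four exchanged (k4 = 4.03 M⁻¹ h⁻¹)
    complex with four exchanged ⇌ isomer of the product (K5 = 1.6, k5 = 0.0311 h⁻¹)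
    crystals ⇌ leaving ligand, rate k6*(cs6 - [leaving ligand]) while solid is left; crystals form when [leaving ligand] > cs6 (cs6 = 20 mM, k6 = 1.12 h⁻¹)
    protic impurity + starting complex → quenched substrate (k7 = 52.8 M⁻¹ h⁻¹)

Incoming ligand replaces leaving ligand on the complex one exchange at a time, up to the fourth. The complex with four exchanged turns into its isomer and back, and the protic impurity quenches starting complex. The growth of crystals changes the conversion of starting complex by nothing, so I set it aside.

I read the flask as a ladder of half-lives. On the first rung the protic impurity, facing starting complex as charged, has a half-life of 0.212 h, much shorter than any exchange. So I take that step as settled: it removes 1.24 mM and leaves 0.0608 M of complex. Hence my quantity 0.969, the incoming ligand per complex left free. A complex can take 4 exchanges and this is under that, so the incoming ligand is the limiting reagent; it is also under one, so some starting complex must stay.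

The next rungs, with ligand as charged, are 0.12 d for step 4, 0.30 d for step 3, 0.48 d for step 1, 0.571 d for the isomer's relaxation and 0.73 d for step 2. A complex with two exchanged therefore passes on faster than one with one exchanged, so I expect the latter to gather. The isomer pair relaxes well within the time, so 38.5% of that pair should stand free.

On the last rung, ligand meeting 0.0608 M of complex at 0.672 M⁻¹ h⁻¹, the smallest exchange constant, has a half-life near 0.707 d, far shorter than the 15 d allowed. I commit to this: the ligand goes first, starting complex stays, and the exchanges counted as [one exchanged] + 2[two exchanged] + 3[three exchanged] + 4([four exchanged] + [isomer]) come to 0.969 per free complex. The complex with one exchanged stays below 95.0%. The split needs integration, so my hand stops here.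

The forecast, at about 0.97 equivalents, says the incoming ligand has run out first, with four exchanged 1.82%, one exchanged 43.3% and two exchanged 11.4%. It also holds that “The leaving ligand has no back reaction, so its crystals don't matter”.

The simulation says the incoming ligand has run out first, with 1.83%, 43.3% and 11.4% in the same order.

At 15.0 d this flask holds 0% of its incoming ligand and 35% of starting complex, and its complexes carry 0.969 exchanges per free complex, against 0.969. The neighbour flask charged with 0.15 M of incoming ligand has 2.47 ligand per free complex, still under 4. It too ends with 0% of its ligand, and 6.59% of starting complex stands. Its complexes carry 2.47 exchanges per free complex, with 15.9% of complex with four exchanged.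

Its constants stand for no real mixture; the run is a simulation.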